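**Strategy.** Ring A is grown on the ring B oxygen, not coupled to it as a finished arene. Its C1 ester lies between two oxygens (C2, C6) with the C4 methyl para to it, a pattern that maps onto a senecioate-derived ketene acetal diene (C2 to C5) and an ynoate (C1, C6). One (4+2) benzannulation of diene 15 with aryloxypropiolate 12 forms C5–C6 and C1–C2, aromatises, and frees the C2 phenol for the last prenylation, while the congested diaryl ether O–C6 bond is already in place, made earlier at an sp carbon. Precursor 12 is the ring B phenol, benzylic alcohol silylated, O-bound to methyl propiolate.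

Key step: step 9

Remark on the chemistry: the target has no stereocentre. The E geometry of 9 and the racemic acetal carbon of 16 are both erased later. The ketene acetal geometry of 15 is left undefined because that carbon becomes aromatic C2.

**Step 1**
Reactants: 1 2-hydroxy-5-methoxybenzaldehyde
Product: 2 3-bromo-2-hydroxy-5-methoxybenzaldehyde
Conditions: Br2, NaOAc, AcOH, rt
Reagents that add atoms: bromine, BrBr
Why: Electrophilic aromatic bromination goes to the only free position ortho to the phenol, which is also meta to the deactivating formyl group, with NaOAc buffering the HBr.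

**Step 2**
Reactants: 2 3-bromo-2-hydroxy-5-methoxybenzaldehyde
Product: 3 2,3-dihydroxy-5-methoxybenzaldehyde
Conditions: aq NaOH, Cu powder (cat.), reflux, N2; then aq HCl
Reagents that add atoms: sodium hydroxide, [Na+].[OH-]
Why: Copper-mediated Ullmann-type hydroxylation of an ortho-bromophenoxide in hot alkali is the established way from bromosalicylaldehydes and bromovanillins to the catechols, and the phenoxide form shields the aldehyde from the Cannizzaro reaction.

**Step 3**
Reactants: 3 2,3-dihydroxy-5-methoxybenzaldehyde; 4 prenyl bromide (1-bromo-3-methylbut-2-ene)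
Product: 5 2-hydroxy-5-methoxy-3-(3-methylbut-2-enyloxy)benzaldehyde
Conditions: NaH (2.1 equiv), DMSO, rt; then 4 (1.0 equiv); then cold 1 M HCl
Reagents that add atoms: none
Why: Williamson etherification of the catechol dianion takes the single equivalent of bromide at the C3 oxygen, which is the more nucleophilic one because the C2 phenoxide is conjugated and chelated with the aldehyde, as known for 2,3-dihydroxybenzaldehyde.

**Step 4**
Reactants: 5 2-hydroxy-5-methoxy-3-(3-methylbut-2-enyloxy)benzaldehyde
Product: 6 2-(hydroxymethyl)-4-methoxy-6-(3-methylbut-2-enyloxy)phenol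
Conditions: NaBH4, MeOH, 0 °C; neutral work-up, used crude
Reagents that add atoms: none
Why: Borohydride reduction of the aldehyde has no competing reducible group, and a neutral work-up avoids ortho-quinone methide formation from the salicyl alcohol.

**Step 5**
Reactants: 6 2-(hydroxymethyl)-4-methoxy-6-(3-methylbut-2-enyloxy)phenol
Product: 7 2-[(tert-butyldimethylsilyloxy)methyl]-4-methoxy-6-(3-methylbut-2-enyloxy)phenol
Conditions: TBSCl (1.05 equiv), imidazole, CH2Cl2, 0 °C
Reagents that add atoms: tert-butyldimethylsilyl chloride, CC(C)(C)[Si](C)(C)Cl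
Why: Silylation under imidazole catalysis should select the primary benzylic alcohol over the 2,6-disubstituted, hydrogen-bonded phenol, as is standard for salicyl alcohols.

**Step 6**
Reactants: 7 2-[(tert-butyldimethylsilyloxy)methyl]-4-methoxy-6-(3-methylbut-2-enyloxy)phenol; 8 trichloroethylene
Product: 9 tert-butyl({2-[(E)-1,2-dichloroethenyloxy]-5-methoxy-3-(3-methylbut-2-enyloxy)phenyl}methoxy)dimethylsilane
Conditions: K2CO3, DMF, 70 °C, under N2 (dichloroacetylene is formed and consumed in solution only)
Reagents that add atoms: none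
Why: In this Greene-type dichlorovinylation the base turns 8 into dichloroacetylene and the phenoxide adds anti across it, so the hindered aryl–oxygen bond forms at an unhindered sp carbon and the E ether results.

**Step 7**
Reactants: 9 tert-butyl({2-[(E)-1,2-dichloroethenyloxy]-5-methoxy-3-(3-methylbut-2-enyloxy)phenyl}methoxy)dimethylsilane
Product: 12 methyl 3-[2-(tert-butyldimethylsilyloxymethyl)-4-methoxy-6-(3-methylbut-2-enyloxy)phenoxy]prop-2-ynoate, via chloroethynyl aryl ether 10 (not isolated), via lithium aryloxyacetylide 11 (not isolated)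
Conditions: n-BuLi (2.3 equiv), THF, −78 °C; then ClCO2Me, −78 to −20 °C; cold aq NaHCO3; used promptly
Reagents that add atoms: methyl chloroformate, COC(=O)Cl
Why: In the Greene ynol ether synthesis, deprotonation and loss of LiCl give chloroalkyne 10, chlorine–lithium exchange gives acetylide 11, and C-acylation by the chloroformate gives the ynoate.

**Step 8**
Reactants: 13 methyl 3-methylbut-2-enoate
Product: 15 1-methoxy-3-methyl-1-(trimethylsilyloxy)buta-1,3-diene, via lithium dienolate 14 (not isolated)
Conditions: LiN(iPr)2 (LDA), THF, −78 °C; then Me3SiCl, −78 °C to rt; distilled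
Reagents that add atoms: chlorotrimethylsilane, C[Si](C)(C)Cl
Why: Kinetic γ-deprotonation of the senecioate and O-silylation of the dienolate is the standard silyl ketene acetal route to this 1,1-dioxygenated diene.

**Step 9**
Reactants: 12 methyl 3-[2-(tert-butyldimethylsilyloxymethyl)-4-methoxy-6-(3-methylbut-2-enyloxy)phenoxy]prop-2-ynoate; 15 1-methoxy-3-methyl-1-(trimethylsilyloxy)buta-1,3-diene
Product: 17 methyl 2-{2-[(tert-butyldimethylsilyloxy)methyl]-4-methoxy-6-(3-methylbut-2-enyloxy)phenoxy}-6-hydroxy-4-methylbenzoate, via cyclohexadiene cycloadduct 16 (not isolated)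
Conditions: 15 (3 equiv), PhMe, 90 °C, sealed; then 10% aq citric acid, THF, rt
Reagents that add atoms: none
Why: Proposed new method: the CH2 terminus of 15, which carries the largest HOMO coefficient, should attack the alkyne carbon of 12 that is β to the ester and bears the aryloxy group, and the α-carbon then bonds to the acetal carbon, either in one asynchronous (4+2) cycloaddition or as a Mukaiyama–Michael addition followed by closure of the allenoate onto the oxocarbenium carbon, both giving cyclohexa-1,4-diene 16. The closest known reaction type is the Diels–Alder benzannulation of 1-alkoxy-1-silyloxybuta-1,3-dienes with propiolates and acetylenedicarboxylates to give salicylates, extended here to a push–pull 3-aryloxypropiolate. Ring A is closed as a six-membered carbocycle by intermolecular (4+2) annulation, the C5–C6 and C1–C2 bonds forming in the same operation. No stereocentre results, because the stereogenic acetal carbon of 16 is flattened when 16 loses methanol and the trimethylsilyl group to become the phenol. The step needs regioselectivity that places the ester between the two oxygens, and the polarisation of both partners secures it: the ester makes the aryloxy-bearing carbon of 12 the electrophilic terminus and the acetal oxygens make the CH2 end of 15 the nucleophilic one. The aryloxy group is kept because it sits on an sp2 carbon of 16 and only the acetal carbon carries leaving groups.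

**Step 10**
Reactants: 17 methyl 2-{2-[(tert-butyldimethylsilyloxy)methyl]-4-methoxy-6-(3-methylbut-2-enyloxy)phenoxy}-6-hydroxy-4-methylbenzoate; 4 prenyl bromide
Product: 18 methyl 2-{2-[(tert-butyldimethylsilyloxy)methyl]-4-methoxy-6-(3-methylbut-2-enyloxy)phenoxy}-4-methyl-6-(3-methylbut-2-enyloxy)benzoate
Conditions: K2CO3, DMF, rt to 40 °C
Reagents that add atoms: none
Why: Williamson alkylation of the salicylate hydroxyl, the only acidic OH, while the silyl ether keeps the benzylic oxygen from attacking the neighbouring ester under base.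

**Step 11**
Reactants: 18 methyl 2-{2-[(tert-butyldimethylsilyloxy)methyl]-4-methoxy-6-(3-methylbut-2-enyloxy)phenoxy}-4-methyl-6-(3-methylbut-2-enyloxy)benzoate
Product: 19 methyl 2-[2-(hydroxymethyl)-4-methoxy-6-(3-methylbut-2-enyloxy)phenoxy]-4-methyl-6-(3-methylbut-2-enyloxy)benzoate (CNP0561346.0)
Conditions: Bu4NF, AcOH (1:1), THF, 0 °C to rt
Reagents that add atoms: none
Why: Fluoride cleaves the silyl ether, and the acetic acid buffer keeps the freed benzylic oxygen protonated so that it does not close the eight-membered lactone onto the ring A ester.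

**Compound list**
1 | 2-hydroxy-5-methoxybenzaldehyde | COc1ccc(O)c(C=O)c1 | starting material
2 | 3-bromo-2-hydroxy-5-methoxybenzaldehyde | COc1cc(Br)c(O)c(C=O)c1 | intermediate
3 | 2,3-dihydroxy-5-methoxybenzaldehyde | COc1cc(O)c(O)c(C=O)c1 | intermediate
4 | prenyl bromide (1-bromo-3-methylbut-2-ene) | CC(C)=CCBr | starting material
5 | 2-hydroxy-5-methoxy-3-(3-methylbut-2-enyloxy)benzaldehyde | COc1cc(OCC=C(C)C)c(O)c(C=O)c1 | intermediate
6 | 2-(hydroxymethyl)-4-methoxy-6-(3-methylbut-2-enyloxy)phenol | COc1cc(CO)c(O)c(OCC=C(C)C)c1 | intermediate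
7 | 2-[(tert-butyldimethylsilyloxy)methyl]-4-methoxy-6-(3-methylbut-2-enyloxy)phenol | COc1cc(CO[Si](C)(C)C(C)(C)C)c(O)c(OCC=C(C)C)c1 | intermediate
8 | trichloroethylene | ClC=C(Cl)Cl | starting material
9 | tert-butyl({2-[(E)-1,2-dichloroethenyloxy]-5-methoxy-3-(3-methylbut-2-enyloxy)phenyl}methoxy)dimethylsilane | Cl/C=C(/Cl)Oc1c(CO[Si](C)(C)C(C)(C)C)cc(OC)cc1OCC=C(C)C | intermediate
10 | tert-butyl({2-(chloroethynyloxy)-5-methoxy-3-(3-methylbut-2-enyloxy)phenyl}methoxy)dimethylsilane | ClC#COc1c(CO[Si](C)(C)C(C)(C)C)cc(OC)cc1OCC=C(C)C | intermediate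
11 | {[2-(tert-butyldimethylsilyloxymethyl)-4-methoxy-6-(3-methylbut-2-enyloxy)phenoxy]ethynyl}lithium | [Li]C#COc1c(CO[Si](C)(C)C(C)(C)C)cc(OC)cc1OCC=C(C)C | intermediate
12 | methyl 3-[2-(tert-butyldimethylsilyloxymethyl)-4-methoxy-6-(3-methylbut-2-enyloxy)phenoxy]prop-2-ynoate | COC(=O)C#COc1c(CO[Si](C)(C)C(C)(C)C)cc(OC)cc1OCC=C(C)C | intermediate
13 | methyl 3-methylbut-2-enoate | COC(=O)C=C(C)C | starting material
14 | lithium 1-methoxy-3-methylbuta-1,3-dien-1-olate | [Li]OC(OC)=CC(C)=C | intermediate
15 | 1-methoxy-3-methyl-1-(trimethylsilyloxy)buta-1,3-diene (geometry undefined) | COC(O[Si](C)(C)C)=CC(C)=C | intermediate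
16 | methyl 2-[2-(tert-butyldimethylsilyloxymethyl)-4-methoxy-6-(3-methylbut-2-enyloxy)phenoxy]-6-methoxy-4-methyl-6-(trimethylsilyloxy)cyclohexa-1,4-diene-1-carboxylate (racemic) | COC(=O)C1=C(Oc2c(CO[Si](C)(C)C(C)(C)C)cc(OC)cc2OCC=C(C)C)CC(C)=CC1(OC)O[Si](C)(C)C | intermediate
17 | methyl 2-{2-[(tert-butyldimethylsilyloxy)methyl]-4-methoxy-6-(3-methylbut-2-enyloxy)phenoxy}-6-hydroxy-4-methylbenzoate | COC(=O)c1c(O)cc(C)cc1Oc1c(CO[Si](C)(C)C(C)(C)C)cc(OC)cc1OCC=C(C)C | intermediate
18 | methyl 2-{2-[(tert-butyldimethylsilyloxy)methyl]-4-methoxy-6-(3-methylbut-2-enyloxy)phenoxy}-4-methyl-6-(3-methylbut-2-enyloxy)benzoate | COC(=O)c1c(OCC=C(C)C)cc(C)cc1Oc1c(CO[Si](C)(C)C(C)(C)C)cc(OC)cc1OCC=C(C)C | intermediate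
19 | methyl 2-[2-(hydroxymethyl)-4-methoxy-6-(3-methylbut-2-enyloxy)phenoxy]-4-methyl-6-(3-methylbut-2-enyloxy)benzoate | COC(=O)c1c(OCC=C(C)C)cc(C)cc1Oc1c(CO)cc(OC)cc1OCC=C(C)C | target

**Count.** Total steps: 11. Longest linear sequence: 10 steps (steps 1 to 7, then 9, 10 and 11); step 8 is the one-step side branch.

**Steps most likely to fail**

1. Step 9 (Proposed new method). The donor-substituted alkyne carbon of 12 may be too weakly electrophilic, so that the diene is lost to hydrolysis or oligomerisation before it adds, and stronger heating would start Claisen rearrangement of the aryl prenyl ether. The fallback uses known chemistry, brings ring A in as a finished arene, sets out from 7 and comes back to the route at 18. Commercial 3-bromo-5-methylphenol (Cc1cc(O)cc(Br)c1) is alkylated with 4 (K2CO3, acetone) to 1-bromo-3-methyl-5-(3-methylbut-2-enyloxy)benzene F1. LiN(iPr)2 in THF at −78 °C then removes the proton between bromine and oxygen to give 2-bromo-4-methyl-6-(3-methylbut-2-enyloxy)phenyllithium F2, which is quenched cold with methyl chloroformate to methyl 2-bromo-4-methyl-6-(3-methylbut-2-enyloxy)benzoate F3. Ullmann diaryl ether coupling of phenol 7 with F3 (CuI, picolinic acid, K3PO4, DMSO, 90 °C), helped by the ortho ester of the bromide, should give 18, and step 11 completes the synthesis.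

2. Step 7. Butyllithium may add to the aryloxyalkyne or metalate ring B between its two alkoxy groups, and the push–pull ynoate may hydrate or polymerise on isolation. The fallback uses no organolithium, brings the ester in together with the two alkyne carbons, sets out from 7 and comes back at 12. Phenol 7 and methyl 3,3-dibromoprop-2-enoate (COC(=O)C=C(Br)Br; Cs2CO3, DMF, rt) should give, by addition–elimination at the dibromovinyl carbon, methyl 3-bromo-3-[2-(tert-butyldimethylsilyloxymethyl)-4-methoxy-6-(3-methylbut-2-enyloxy)phenoxy]prop-2-enoate F4 (either geometry). KN(SiMe3)2 in THF at −78 °C then removes HBr through the allenolate (E1cB) to give 12, which is taken directly into step 9.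

3. Step 2. In hot alkali the electron-rich catechol may be oxidised, or the bromide may be reduced off instead of substituted. The fallback replaces nucleophilic hydroxylation by borylation and oxidation, sets out from 2 and comes back at 3. Miyaura borylation of 2 (bis(pinacolato)diboron, CC1(C)OB(OC1(C)C)B1OC(C)(C)C(C)(C)O1; PdCl2(dppf), where dppf is 1,1'-bis(diphenylphosphino)ferrocene; KOAc, dioxane, 90 °C) gives 2-hydroxy-5-methoxy-3-(4,4,5,5-tetramethyl-1,3,2-dioxaborolan-2-yl)benzaldehyde F5. N-Methylmorpholine N-oxide in CH2Cl2 at rt then turns the carbon–boron bond into carbon–oxygen without Dakin oxidation of the aldehyde, giving 3.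

**Further compounds**
F1 | step 9 | 1-bromo-3-methyl-5-(3-methylbut-2-enyloxy)benzene | Cc1cc(Br)cc(OCC=C(C)C)c1
F2 | step 9 | 2-bromo-4-methyl-6-(3-methylbut-2-enyloxy)phenyllithium | [Li]c1c(Br)cc(C)cc1OCC=C(C)C
F3 | step 9 | methyl 2-bromo-4-methyl-6-(3-methylbut-2-enyloxy)benzoate | COC(=O)c1c(Br)cc(C)cc1OCC=C(C)C
F4 | step 7 | methyl 3-bromo-3-[2-(tert-butyldimethylsilyloxymethyl)-4-methoxy-6-(3-methylbut-2-enyloxy)phenoxy]prop-2-enoate | COC(=O)C=C(Br)Oc1c(CO[Si](C)(C)C(C)(C)C)cc(OC)cc1OCC=C(C)C
F5 | step 2 | 2-hydroxy-5-methoxy-3-(4,4,5,5-tetramethyl-1,3,2-dioxaborolan-2-yl)benzaldehyde | COc1cc(C=O)c(O)c(B2OC(C)(C)C(C)(C)O2)c1
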